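**Strategy.** The 2,3-dihydro-1,4-benzodioxine core (stilbene at C6) is cut at the C2–C3 bond and at the aryl ether bond O4–C4a. Both C2 and C3 are former aldehyde carbons; because C2 already hangs on O1 of the benzo ring, it is reversed in polarity as an α-aryloxybenzyllithium, and C4a, ortho to that oxygen, is made electrophilic as an aryne. In one operation the chiral-ligand-bound carbanion of an open 2-fluoroaryl benzyl ether adds to 3,5-bis(silyloxy)benzaldehyde (C2–C3) and the resulting alkoxide closes on the aryne (O4–C4a), creating the dioxane ring and both stereocentres; olefination, Heck coupling and desilylation finish maackin.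

Key step: step 6

Remark on the chemistry: the target is read as the (2R,3R)-trans isomer (C2 bears the catechol ring, C3 the resorcinol ring); the (S,S)-ligand in step 6 is written on the working assumption that it delivers (R)-C2, and its antipode is used if the sense proves opposite.

Step 1
Reactants: 1 3,4-dihydroxybenzaldehyde
Product: 2 3,4-bis(triisopropylsilyloxy)benzaldehyde
Conditions: TIPSCl (2.5 equiv), imidazole, DMF, rt to 40 °C
Reagents that add atoms: triisopropylsilyl chloride, CC(C)[Si](Cl)(C(C)C)C(C)C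
Why: Imidazole-assisted silylation of both phenols gives TIPS ethers that are inert to organolithium and amide bases, direct ring metalation only weakly, and are removed by fluoride at the end.

Step 2
Reactants: 2 3,4-bis(triisopropylsilyloxy)benzaldehyde
Product: 3 [3,4-bis(triisopropylsilyloxy)phenyl]methanol
Conditions: NaBH4, THF/MeOH, 0 °C
Reagents that add atoms: none
Why: Hydride reduction of the aryl aldehyde should give the benzylic alcohol without touching the aryl silyl ethers.

Step 3
Reactants: 3 [3,4-bis(triisopropylsilyloxy)phenyl]methanol; 4 3-fluoro-4-hydroxybenzaldehyde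
Product: 5 4-{[3,4-bis(triisopropylsilyloxy)phenyl]methoxy}-3-fluorobenzaldehyde
Conditions: PPh3, DIAD, THF, 0 °C to rt
Reagents that add atoms: none
Why: Mitsunobu etherification, in which the acidic fluorophenol (para-formyl) displaces the phosphonium-activated primary benzylic alcohol under neutral conditions that spare silyl ethers and aldehyde.

Step 4
Reactants: 5 4-{[3,4-bis(triisopropylsilyloxy)phenyl]methoxy}-3-fluorobenzaldehyde
Product: 6 1-{[3,4-bis(triisopropylsilyloxy)phenyl]methoxy}-4-(dimethoxymethyl)-2-fluorobenzene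
Conditions: HC(OMe)3, PPTS (cat.), MeOH, rt; Et3N quench
Reagents that add atoms: trimethyl orthoformate, COC(OC)OC; methanol, CO
Why: Acid-catalysed acetalisation masks the aldehyde as a dimethyl acetal that tolerates t-BuLi and lithium amides, and the weak acid leaves the aryl TIPS ethers and the benzyl aryl ether intact.

Step 5
Reactants: 7 3,5-dihydroxybenzaldehyde
Product: 8 3,5-bis(triisopropylsilyloxy)benzaldehyde
Conditions: TIPSCl (2.5 equiv), imidazole, DMF, rt
Reagents that add atoms: triisopropylsilyl chloride, CC(C)[Si](Cl)(C(C)C)C(C)C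
Why: Standard silyl ether protection of both phenols gives a non-enolisable, base-stable aldehyde for the key step.

Step 6
Reactants: 6 1-{[3,4-bis(triisopropylsilyloxy)phenyl]methoxy}-4-(dimethoxymethyl)-2-fluorobenzene; 8 3,5-bis(triisopropylsilyloxy)benzaldehyde
Product: 13 (2R,3R)-2-[3,4-bis(triisopropylsilyloxy)phenyl]-3-[3,5-bis(triisopropylsilyloxy)phenyl]-2,3-dihydro-1,4-benzodioxine-6-carbaldehyde, via α-lithio ether 9 (not isolated), via lithium alkoxide 10 (not isolated), via aryne 11 (not isolated), via benzodioxine acetal 12 (not isolated)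
Conditions: t-BuLi (1.1 equiv), 2,2-bis[(4S)-4-isopropyl-4,5-dihydrooxazol-2-yl]propane (1.2 equiv), hexane/toluene, −78 °C; then 8, −78 °C; then LiTMP (preformed, 3 equiv), THF, −78 to 0 °C; then 1 M HCl, THF, rt
Reagents that add atoms: water, O
Why: Proposed new method: t-BuLi, precomplexed with the chiral bis(oxazoline), removes a benzylic α-aryloxy proton of 6 (favoured by coordination to the ether oxygen; at −78 °C carbanion 9 should not undergo the [1,2]-Wittig shift), 9 adds to aldehyde 8 to forge C2–C3 (10), LiTMP then metalates the one ring position ortho to fluorine, LiF is lost, and the tethered alkoxide of aryne 11 adds to the proximal aryne carbon to forge O4–C4a, after which tetramethylpiperidine protonates the C5 aryllithium and the acid work-up unmasks the aldehyde. The closest known reaction types are the α-lithiation and carbonyl trapping of aryl benzyl ethers, the bis(oxazoline)-mediated enantioselective substitution of lithiated benzylic ethers, and the intramolecular alkoxide capture of arynes made from fluoroarenes; only their merger into a one-flask formal [4+2] annulation is new. The dioxane ring closes in a 6-exo-dig mode, and closure on the distal aryne carbon is geometrically impossible, so the regiochemistry is fixed. C2 (R) is controlled by the ligand–lithium complex, which resolves the configurationally labile carbanion and transfers it with retention; C3 (R) is controlled only by simple diastereoselection in the carbonyl addition, where the two bulky bis(silyloxy)aryl groups avoid each other (threo alkoxide, hence the trans ring), and the cis isomer is removed by chromatography at this stage. The selectivity needed is benzylic over ring metalation in the first stage, which the low temperature, the weakly directing TIPS and acetal groups and the lack of a ring proton between two strong directing groups should secure, and a single aryne in the second stage, secured by the single proton ortho to fluorine.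

Step 7
Reactants: 13 (2R,3R)-2-[3,4-bis(triisopropylsilyloxy)phenyl]-3-[3,5-bis(triisopropylsilyloxy)phenyl]-2,3-dihydro-1,4-benzodioxine-6-carbaldehyde
Product: 14 (2R,3R)-6-ethenyl-2-[3,4-bis(triisopropylsilyloxy)phenyl]-3-[3,5-bis(triisopropylsilyloxy)phenyl]-2,3-dihydro-1,4-benzodioxine
Conditions: Ph3PCH3Br, NaN(SiMe3)2, THF, 0 °C
Reagents that add atoms: methyltriphenylphosphonium bromide, C[P+](c1ccccc1)(c1ccccc1)c1ccccc1.[Br-]
Why: Wittig methylenation of the aryl aldehyde with the preformed non-stabilised ylide should give the styrene without affecting the silyl ethers or the two benzylic ether stereocentres.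

Step 8
Reactants: 15 5-bromobenzene-1,3-diol
Product: 16 1-bromo-3,5-bis(triisopropylsilyloxy)benzene
Conditions: TIPSCl (2.5 equiv), imidazole, DMF, rt
Reagents that add atoms: triisopropylsilyl chloride, CC(C)[Si](Cl)(C(C)C)C(C)C
Why: Silylation of both phenols gives an aryl bromide whose protecting groups match the rest of the molecule, so one fluoride step unveils all six phenols.

Step 9
Reactants: 14 (2R,3R)-6-ethenyl-2-[3,4-bis(triisopropylsilyloxy)phenyl]-3-[3,5-bis(triisopropylsilyloxy)phenyl]-2,3-dihydro-1,4-benzodioxine; 16 1-bromo-3,5-bis(triisopropylsilyloxy)benzene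
Product: 17 (2R,3R)-6-{(E)-2-[3,5-bis(triisopropylsilyloxy)phenyl]ethenyl}-2-[3,4-bis(triisopropylsilyloxy)phenyl]-3-[3,5-bis(triisopropylsilyloxy)phenyl]-2,3-dihydro-1,4-benzodioxine
Conditions: Pd(OAc)2 (5 mol %), P(o-Tol)3, Et3N, DMF, 100 °C
Reagents that add atoms: none
Why: Mizoroki–Heck coupling: oxidative addition of 16 to zerovalent palladium, syn insertion at the terminal alkene carbon of 14 and syn β-hydride elimination should give the (E)-stilbene, with C2 and C3 untouched.

Step 10
Reactants: 17 (2R,3R)-6-{(E)-2-[3,5-bis(triisopropylsilyloxy)phenyl]ethenyl}-2-[3,4-bis(triisopropylsilyloxy)phenyl]-3-[3,5-bis(triisopropylsilyloxy)phenyl]-2,3-dihydro-1,4-benzodioxine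
Product: 18 maackin, 5-[(E)-2-[(2R,3R)-2-(3,4-dihydroxyphenyl)-3-(3,5-dihydroxyphenyl)-2,3-dihydro-1,4-benzodioxin-6-yl]ethenyl]benzene-1,3-diol
Conditions: Bu4NF (7 equiv), AcOH (7 equiv), THF, 0 °C to rt, argon
Reagents that add atoms: none
Why: Fluoride cleaves the six aryl Si–O bonds while acetic acid buffers the phenoxides, so the catechol para to C2 should not open the dioxane through a quinone methide; the trans ring is in any case the thermodynamic isomer and C3 cannot epimerise.

**Compound list**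

1 | 3,4-dihydroxybenzaldehyde | O=Cc1ccc(O)c(O)c1 | starting material
2 | 3,4-bis(triisopropylsilyloxy)benzaldehyde | O=Cc1ccc(O[Si](C(C)C)(C(C)C)C(C)C)c(O[Si](C(C)C)(C(C)C)C(C)C)c1 | intermediate
3 | [3,4-bis(triisopropylsilyloxy)phenyl]methanol | OCc1ccc(O[Si](C(C)C)(C(C)C)C(C)C)c(O[Si](C(C)C)(C(C)C)C(C)C)c1 | intermediate
4 | 3-fluoro-4-hydroxybenzaldehyde | O=Cc1ccc(O)c(F)c1 | starting material
5 | 4-{[3,4-bis(triisopropylsilyloxy)phenyl]methoxy}-3-fluorobenzaldehyde | O=Cc1ccc(OCc2ccc(O[Si](C(C)C)(C(C)C)C(C)C)c(O[Si](C(C)C)(C(C)C)C(C)C)c2)c(F)c1 | intermediate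
6 | 1-{[3,4-bis(triisopropylsilyloxy)phenyl]methoxy}-4-(dimethoxymethyl)-2-fluorobenzene | COC(OC)c1ccc(OCc2ccc(O[Si](C(C)C)(C(C)C)C(C)C)c(O[Si](C(C)C)(C(C)C)C(C)C)c2)c(F)c1 | intermediate
7 | 3,5-dihydroxybenzaldehyde | O=Cc1cc(O)cc(O)c1 | starting material
8 | 3,5-bis(triisopropylsilyloxy)benzaldehyde | O=Cc1cc(O[Si](C(C)C)(C(C)C)C(C)C)cc(O[Si](C(C)C)(C(C)C)C(C)C)c1 | intermediate
9 | α-lithio ether: {[3,4-bis(triisopropylsilyloxy)phenyl][4-(dimethoxymethyl)-2-fluorophenoxy]methyl}lithium (ligand-bound, not isolated) | COC(OC)c1ccc(OC([Li])c2ccc(O[Si](C(C)C)(C(C)C)C(C)C)c(O[Si](C(C)C)(C(C)C)C(C)C)c2)c(F)c1 | intermediate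
10 | lithium (1R,2R)-1-[3,5-bis(triisopropylsilyloxy)phenyl]-2-[3,4-bis(triisopropylsilyloxy)phenyl]-2-[4-(dimethoxymethyl)-2-fluorophenoxy]ethan-1-olate (not isolated) | COC(OC)c1ccc(O[C@H](c2ccc(O[Si](C(C)C)(C(C)C)C(C)C)c(O[Si](C(C)C)(C(C)C)C(C)C)c2)[C@H](O[Li])c2cc(O[Si](C(C)C)(C(C)C)C(C)C)cc(O[Si](C(C)C)(C(C)C)C(C)C)c2)c(F)c1 | intermediate
11 | aryne: lithium (1R,2R)-alkoxide of 10 after loss of LiF, with a 2,3-didehydroarene (not isolated) | COC(OC)C1=CC=C(O[C@H](c2ccc(O[Si](C(C)C)(C(C)C)C(C)C)c(O[Si](C(C)C)(C(C)C)C(C)C)c2)[C@H](O[Li])c2cc(O[Si](C(C)C)(C(C)C)C(C)C)cc(O[Si](C(C)C)(C(C)C)C(C)C)c2)C#C1 | intermediate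
12 | (2R,3R)-6-(dimethoxymethyl)-2-[3,4-bis(triisopropylsilyloxy)phenyl]-3-[3,5-bis(triisopropylsilyloxy)phenyl]-2,3-dihydro-1,4-benzodioxine (not isolated) | COC(OC)c1ccc2c(c1)O[C@H](c1cc(O[Si](C(C)C)(C(C)C)C(C)C)cc(O[Si](C(C)C)(C(C)C)C(C)C)c1)[C@@H](c1ccc(O[Si](C(C)C)(C(C)C)C(C)C)c(O[Si](C(C)C)(C(C)C)C(C)C)c1)O2 | intermediate
13 | (2R,3R)-2-[3,4-bis(triisopropylsilyloxy)phenyl]-3-[3,5-bis(triisopropylsilyloxy)phenyl]-2,3-dihydro-1,4-benzodioxine-6-carbaldehyde | O=Cc1ccc2c(c1)O[C@H](c1cc(O[Si](C(C)C)(C(C)C)C(C)C)cc(O[Si](C(C)C)(C(C)C)C(C)C)c1)[C@@H](c1ccc(O[Si](C(C)C)(C(C)C)C(C)C)c(O[Si](C(C)C)(C(C)C)C(C)C)c1)O2 | intermediate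
14 | (2R,3R)-6-ethenyl-2-[3,4-bis(triisopropylsilyloxy)phenyl]-3-[3,5-bis(triisopropylsilyloxy)phenyl]-2,3-dihydro-1,4-benzodioxine | C=Cc1ccc2c(c1)O[C@H](c1cc(O[Si](C(C)C)(C(C)C)C(C)C)cc(O[Si](C(C)C)(C(C)C)C(C)C)c1)[C@@H](c1ccc(O[Si](C(C)C)(C(C)C)C(C)C)c(O[Si](C(C)C)(C(C)C)C(C)C)c1)O2 | intermediate
15 | 5-bromobenzene-1,3-diol | Oc1cc(O)cc(Br)c1 | starting material
16 | 1-bromo-3,5-bis(triisopropylsilyloxy)benzene | Brc1cc(O[Si](C(C)C)(C(C)C)C(C)C)cc(O[Si](C(C)C)(C(C)C)C(C)C)c1 | intermediate
17 | hexakis-O-triisopropylsilyl maackin | CC(C)[Si](C(C)C)(C(C)C)Oc1cc(O[Si](C(C)C)(C(C)C)C(C)C)cc(/C=C/c2ccc3c(c2)O[C@H](c2cc(O[Si](C(C)C)(C(C)C)C(C)C)cc(O[Si](C(C)C)(C(C)C)C(C)C)c2)[C@@H](c2ccc(O[Si](C(C)C)(C(C)C)C(C)C)c(O[Si](C(C)C)(C(C)C)C(C)C)c2)O3)c1 | intermediate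
18 | maackin | Oc1cc(O)cc(/C=C/c2ccc3c(c2)O[C@H](c2cc(O)cc(O)c2)[C@@H](c2ccc(O)c(O)c2)O3)c1 | target

**Totals.** Total step count: 10. Longest linear sequence: 8 steps (1, 2, 3, 4, 6, 7, 9, 10).

**Steps most likely to fail**

1. Step 6. What may go wrong: ring metalation of the fluoroarene competing with benzylic deprotonation, and weak facial control in the carbonyl addition eroding diastereomeric and enantiomeric purity. Fallback (known chemistry, bonds and stereocentres made in separate catalyst-controlled operations): setting out from 6, lithiation with t-BuLi in THF at −78 °C without ligand and addition to 8 gives, after aqueous quench, the stereorandom adduct alcohol F1. Dess–Martin oxidation gives the α-aryloxy ketone F2, whose α-centre epimerises readily. Asymmetric transfer hydrogenation under dynamic kinetic resolution with RuCl[(S,S)-TsDPEN](p-cymene) and HCO2H–Et3N in DMF (catalyst sense chosen by analogy with the benzoin to hydrobenzoin reduction) should give the (1R,2R)-alcohol F3. Treatment of F3 with LiTMP in THF (aryne closure) and acidic work-up returns to the route at 13.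

2. Step 9. What may go wrong: slow oxidative addition of the hindered aryl bromide, arylation at the internal alkene carbon, or thermal loss of silyl groups at 100 °C. Fallback: setting out from 14, the stilbene is closed by olefin cross-metathesis instead. Wittig methylenation of 8 (Ph3PCH3Br, NaN(SiMe3)2) gives 3,5-bis(triisopropylsilyloxy)styrene F4, and cross-metathesis of 14 with excess F4 (second-generation Grubbs catalyst, RuCl2(PCy3)(H2IMes)(=CHPh), CH2Cl2, 40 °C) should give the (E)-stilbene, returning at 17.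

3. Step 10. What may go wrong: opening of the dioxane ring through the para-phenoxide (quinone methide formation) and air oxidation of the free polyphenol during fluoride treatment and purification. Fallback: setting out from 17, desilylation with HF·pyridine in THF/pyridine is followed in the same flask by Ac2O to give maackin hexaacetate F5, which is purified in this stable form and then cleaved under neutral conditions (NH4OAc, MeOH/H2O, rt), returning at 18.

**Further compounds**

F1 | step 6 | 1-[3,5-bis(triisopropylsilyloxy)phenyl]-2-[3,4-bis(triisopropylsilyloxy)phenyl]-2-[4-(dimethoxymethyl)-2-fluorophenoxy]ethan-1-ol (mixture of stereoisomers) | COC(OC)c1ccc(OC(c2ccc(O[Si](C(C)C)(C(C)C)C(C)C)c(O[Si](C(C)C)(C(C)C)C(C)C)c2)C(O)c2cc(O[Si](C(C)C)(C(C)C)C(C)C)cc(O[Si](C(C)C)(C(C)C)C(C)C)c2)c(F)c1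
F2 | step 6 | 1-[3,5-bis(triisopropylsilyloxy)phenyl]-2-[3,4-bis(triisopropylsilyloxy)phenyl]-2-[4-(dimethoxymethyl)-2-fluorophenoxy]ethan-1-one | COC(OC)c1ccc(OC(c2ccc(O[Si](C(C)C)(C(C)C)C(C)C)c(O[Si](C(C)C)(C(C)C)C(C)C)c2)C(=O)c2cc(O[Si](C(C)C)(C(C)C)C(C)C)cc(O[Si](C(C)C)(C(C)C)C(C)C)c2)c(F)c1
F3 | step 6 | (1R,2R)-1-[3,5-bis(triisopropylsilyloxy)phenyl]-2-[3,4-bis(triisopropylsilyloxy)phenyl]-2-[4-(dimethoxymethyl)-2-fluorophenoxy]ethan-1-ol | COC(OC)c1ccc(O[C@H](c2ccc(O[Si](C(C)C)(C(C)C)C(C)C)c(O[Si](C(C)C)(C(C)C)C(C)C)c2)[C@H](O)c2cc(O[Si](C(C)C)(C(C)C)C(C)C)cc(O[Si](C(C)C)(C(C)C)C(C)C)c2)c(F)c1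
F4 | step 9 | 3,5-bis(triisopropylsilyloxy)styrene | C=Cc1cc(O[Si](C(C)C)(C(C)C)C(C)C)cc(O[Si](C(C)C)(C(C)C)C(C)C)c1
F5 | step 10 | maackin hexaacetate | CC(=O)Oc1cc(OC(C)=O)cc(/C=C/c2ccc3c(c2)O[C@H](c2cc(OC(C)=O)cc(OC(C)=O)c2)[C@@H](c2ccc(OC(C)=O)c(OC(C)=O)c2)O3)c1
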